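**Plan**
- Retrosynthesis: after removing the acetates and the C15 silyl group and returning C2–OH and C6–OH to ketones, ring A is opened by cutting C3–C4 and C5–C10 together (retro-[4+2]). The resulting acyclic triene is then cut at C9–C10, at C8–CH3/C9–I, at C5–C6 and at C7–C8.
- Enabling feature: ring A carries oxygen at C2, 1,4 to C5, whose neighbour C6 is also oxygenated. Ring A is therefore the adduct of a 2-silyloxydiene (C3=C2–C1=C10) and an enone (C4=C5–C6=O), and C6–C7–C8=C9 of ring B is a four-atom tether between C5 and C10.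
- Forward order: side-chain enyne → ynone → C7 carbinol → Z tetrasubstituted iodoalkene → enone → bis-enone (Suzuki coupling) → silyloxytriene → rings A and B closed together → C6 reduction, C2 unmasking and reduction, acetylation, desilylation.
- Stereochemistry: C7 from asymmetric transfer hydrogenation; C5 and C10 from C7 in the cycloaddition; 6β-OH by α-face hydride attack; 2α-OH by dissolving-metal reduction. Alkene geometries come from HWE olefination, chelate-controlled anti carbomagnesiation and syn borylcupration.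

Key step: step 14

Remark: labdane numbering is used for ring compounds (ring A = C1–C5, C10; ring B = C5–C10; C11–C16 side chain on C9; C17 on C8; C18/C19 on C4; C20 on C10); β is the face of the C10 methyl group, α the opposite face.
Remark: the (R,R) catalyst in step 5 is assigned on the assumption that the alkynyl group takes the place it takes in simple alkynyl ketones.

Step 1
Reactants: 1 hex-5-yn-2-one; 2 triethyl phosphonoacetate
Product: 3 ethyl (2E)-3-methylhept-2-en-6-ynoate
Conditions: NaH, THF, 0 °C to rt; chromatographic removal of the minor Z isomer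
Reagents that add atoms: none
Why: Horner–Wadsworth–Emmons olefination of a methyl ketone with a stabilised phosphonate anion should favour the E trisubstituted enoate (ester trans to the larger chain), and the terminal alkyne is not deprotonated by this anion.

Step 2
Reactants: 3 ethyl (2E)-3-methylhept-2-en-6-ynoate
Product: 4 (2E)-3-methylhept-2-en-6-yn-1-ol
Conditions: i-Bu2AlH (2.2 equiv), CH2Cl2, −78 °C; aq. potassium sodium tartrate
Reagents that add atoms: none
Why: 1,2-reduction of an α,β-unsaturated ester by i-Bu2AlH at low temperature should give the allylic alcohol without touching the alkyne or the alkene geometry.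

Step 3
Reactants: 4 (2E)-3-methylhept-2-en-6-yn-1-ol
Product: 5 triisopropyl{[(2E)-3-methylhept-2-en-6-yn-1-yl]oxy}silane
Conditions: i-Pr3SiCl, imidazole, DMF, rt
Reagents that add atoms: chlorotriisopropylsilane, CC(C)[Si](Cl)(C(C)C)C(C)C
Why: Silyl ether formation at a primary alcohol; the triisopropylsilyl group is chosen because it should survive Grignard reagents, hydride, buffered HF at 0 °C and Li/NH3 and can be removed last without touching acetates.

Step 4
Reactants: 5 triisopropyl{[(2E)-3-methylhept-2-en-6-yn-1-yl]oxy}silane; 6 acetoxyacetyl chloride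
Product: 9 (7E)-7-methyl-2-oxo-9-[(triisopropylsilyl)oxy]non-7-en-3-yn-1-yl acetate, via alkynyllithium 7 (not isolated), via alkynylzinc chloride 8 (not isolated)
Conditions: n-BuLi, THF, −78 °C; ZnCl2, −78 to 0 °C; then 6, Pd(PPh3)4 (5 mol %), 0 °C to rt
Reagents that add atoms: none
Why: Negishi acylation of an alkynylzinc chloride with an acid chloride under Pd(PPh3)4 catalysis needs no amine base, which avoids ketene formation from the α-acyloxy acid chloride and leaves the acetate intact.

Step 5
Reactants: 9 (7E)-7-methyl-2-oxo-9-[(triisopropylsilyl)oxy]non-7-en-3-yn-1-yl acetate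
Product: 10 (2S,7E)-2-hydroxy-7-methyl-9-[(triisopropylsilyl)oxy]non-7-en-3-yn-1-yl acetate
Conditions: Ru[(R,R)-TsNCH(Ph)CH(Ph)NH](p-cymene) (2 mol %), i-PrOH, rt
Reagents that add atoms: none
Why: Noyori asymmetric transfer hydrogenation of an alkynyl ketone, in which the catalyst tells the alkynyl from the alkyl flank and delivers hydride to one carbonyl face, should set the carbinol carbon (labdane C7) as S, the only stereocenter carried into the key step.

Step 6
Reactants: 10 (2S,7E)-2-hydroxy-7-methyl-9-[(triisopropylsilyl)oxy]non-7-en-3-yn-1-yl acetate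
Product: 13 (2S,3Z,7E)-4-iodo-3,7-dimethyl-9-[(triisopropylsilyl)oxy]nona-3,7-diene-1,2-diol, via bis(bromomagnesium) alkoxide 11 (not isolated), via cyclic alkenylmagnesium chelate 12 (not isolated)
Conditions: MeMgBr (6 equiv), CuI (0.2 equiv), THF, 0 °C to reflux; then I2, −78 to 0 °C; aq. Na2S2O3/NH4Cl
Reagents that add atoms: methylmagnesium bromide, C[Mg]Br; iodine, II
Why: Alkoxide-directed CuI-catalysed anti carbomagnesiation of a propargylic alcohol (excess Grignard reagent first removes the acetate) should deliver methyl to the alkyne carbon next to the carbinol and magnesium to the distal carbon inside a five-membered chelate, so that iodinolysis with retention gives the Z tetrasubstituted iodoalkene with iodine cis to the carbinol carbon.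

Step 7
Reactants: 13 (2S,3Z,7E)-4-iodo-3,7-dimethyl-9-[(triisopropylsilyl)oxy]nona-3,7-diene-1,2-diol
Product: 14 (2S,3Z,7E)-4-iodo-3,7-dimethyl-1,2-bis[(triethylsilyl)oxy]-9-[(triisopropylsilyl)oxy]nona-3,7-diene
Conditions: Et3SiCl (2.5 equiv), imidazole, DMAP (cat.), DMF, 0 °C to rt
Reagents that add atoms: chlorotriethylsilane, CC[Si](Cl)(CC)CC
Why: Imidazole-promoted silylation of both hydroxyls prepares the differentiation of the primary and the secondary oxygen in step 8.

Step 8
Reactants: 14 (2S,3Z,7E)-4-iodo-3,7-dimethyl-1,2-bis[(triethylsilyl)oxy]-9-[(triisopropylsilyl)oxy]nona-3,7-diene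
Product: 15 (2S,3Z,7E)-4-iodo-3,7-dimethyl-2-[(triethylsilyl)oxy]-9-[(triisopropylsilyl)oxy]nona-3,7-dienal
Conditions: (COCl)2 (4 equiv), DMSO (8 equiv), CH2Cl2, −78 to −30 °C; then Et3N, −78 °C to rt
Reagents that add atoms: none
Why: Under Swern conditions a primary triethylsilyl ether is cleaved and oxidised directly to the aldehyde while the hindered secondary allylic triethylsilyl ether stays, and the low temperature guards the α-silyloxy stereocenter.

Step 9
Reactants: 15 (2S,3Z,7E)-4-iodo-3,7-dimethyl-2-[(triethylsilyl)oxy]-9-[(triisopropylsilyl)oxy]nona-3,7-dienal; 16 (2-methylprop-1-en-1-yl)magnesium bromide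
Product: 17 (5S,6Z,10E)-7-iodo-2,6,10-trimethyl-5-[(triethylsilyl)oxy]-12-[(triisopropylsilyl)oxy]dodeca-2,6,10-trien-4-ol (both C4 epimers)
Conditions: THF, −78 °C; aq. NH4Cl
Reagents that add atoms: none
Why: 1,2-Addition of an alkenyl Grignard reagent to the aldehyde at −78 °C, where iodine–magnesium exchange at the alkenyl iodide is slow, should give the allylic alcohol, whose new carbinol centre is erased in step 10.

Step 10
Reactants: 17 (5S,6Z,10E)-7-iodo-2,6,10-trimethyl-5-[(triethylsilyl)oxy]-12-[(triisopropylsilyl)oxy]dodeca-2,6,10-trien-4-ol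
Product: 18 (5S,6Z,10E)-7-iodo-2,6,10-trimethyl-5-[(triethylsilyl)oxy]-12-[(triisopropylsilyl)oxy]dodeca-2,6,10-trien-4-one
Conditions: Dess–Martin periodinane, NaHCO3, CH2Cl2, 0 °C to rt
Reagents that add atoms: none
Why: Dess–Martin oxidation of the allylic alcohol under buffered, non-basic conditions should give the α-silyloxy enone without epimerising the neighbouring stereocenter.

Step 11
Reactants: 19 pent-3-yn-2-one
Product: 20 (3Z)-4-(4,4,5,5-tetramethyl-1,3,2-dioxaborolan-2-yl)pent-3-en-2-one
Conditions: B2pin2 (1.1 equiv), CuCl (3 mol %), NaOt-Bu (6 mol %), Xantphos (3 mol %), MeOH (2 equiv), THF, rt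
Reagents that add atoms: bis(pinacolato)diboron, CC1(C)OB(OC1(C)C)B1OC(C)(C)C(C)(C)O1
Why: Copper-catalysed β-borylation of an ynone (syn borylcupration, then protonation) places boron on the β-carbon cis to the new vinylic hydrogen and trans to the acetyl group, which is the geometry needed at C10=C1.

Step 12
Reactants: 18 (5S,6Z,10E)-7-iodo-2,6,10-trimethyl-5-[(triethylsilyl)oxy]-12-[(triisopropylsilyl)oxy]dodeca-2,6,10-trien-4-one; 20 (3Z)-4-(4,4,5,5-tetramethyl-1,3,2-dioxaborolan-2-yl)pent-3-en-2-one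
Product: 21 (3E,5Z,7S)-4,6,10-trimethyl-5-{(3E)-3-methyl-5-[(triisopropylsilyl)oxy]pent-3-en-1-yl}-7-[(triethylsilyl)oxy]undeca-3,5,9-triene-2,8-dione
Conditions: Pd(dppf)Cl2 (10 mol %), K3PO4 (3 equiv), THF/H2O 10:1, rt to 40 °C, dark
Reagents that add atoms: none
Why: Suzuki–Miyaura coupling of an alkenyl iodide with an alkenylboronate proceeds with retention at both partners and should give the Z tetrasubstituted C8=C9 and the E C10=C1 alkene of the bis-enone.

Step 13
Reactants: 21 (3E,5Z,7S)-4,6,10-trimethyl-5-{(3E)-3-methyl-5-[(triisopropylsilyl)oxy]pent-3-en-1-yl}-7-[(triethylsilyl)oxy]undeca-3,5,9-triene-2,8-dione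
Product: 23 (5S,6Z,8E)-10-[(tert-butyldimethylsilyl)oxy]-2,6,8-trimethyl-7-{(3E)-3-methyl-5-[(triisopropylsilyl)oxy]pent-3-en-1-yl}-5-[(triethylsilyl)oxy]undeca-2,6,8,10-tetraen-4-one, via lithium dienolate 22 (not isolated)
Conditions: LiN(i-Pr)2 (1.05 equiv), THF, −78 °C; then t-BuMe2SiCl, DMPU, −78 to −20 °C; pentane/aq. NaHCO3, filtration through basic alumina
Reagents that add atoms: tert-butyl(chloro)dimethylsilane, CC(C)(C)[Si](C)(C)Cl
Why: Kinetic enolisation should remove a proton from the unhindered acetyl methyl group rather than the hindered tertiary α-silyloxy hydrogen or the γ-methyl hydrogens of the other enone, and O-silylation (silyl enol ether formation) then gives the cross-conjugated 2-silyloxydiene.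

Step 14
Reactants: 23 (5S,6Z,8E)-10-[(tert-butyldimethylsilyl)oxy]-2,6,8-trimethyl-7-{(3E)-3-methyl-5-[(triisopropylsilyl)oxy]pent-3-en-1-yl}-5-[(triethylsilyl)oxy]undeca-2,6,8,10-tetraen-4-one
Product: 24 2-[(tert-butyldimethylsilyl)oxy]-7α-[(triethylsilyl)oxy]-15-[(triisopropylsilyl)oxy]labda-1,8,13E-trien-6-one (5S,7S,10S; H-5 α, C10 methyl β)
Conditions: toluene (0.005 M), BHT, N,O-bis(trimethylsilyl)acetamide (0.2 equiv), sealed tube, 160 °C
Reagents that add atoms: none
Why: Thermal type 1 intramolecular Diels–Alder reaction, concerted but asynchronous, in which the HOMO of the 2-silyloxydiene (C3=C2–C1=C10) meets the LUMO of the s-cis enone (C4=C5–C6=O) with the C3–C4 bond leading, the donor at C2 and the acceptor at C6 being matched with the regiochemistry the tether imposes. The closest known reaction type is the cyclisation of 1,7,9-decatrien-3-ones that carry a 2-silyloxydiene. Ring A is closed by the [4+2] event itself, and ring B is closed through C5–C10 as the fused six-membered ring spanned by the tether C6–C7–C8=C9 that joins the dienophile to the diene terminus C10. C5 and C10 are set relative to each other by the exo placement of the tether carbonyl (H-5 endo), which should give the trans ring fusion because this transition state lets ring B form as a half-chair with the enone s-cis and keeps the tether out from under the diene. Their absolute sense comes from C7, whose OSiEt3 group should sit pseudoaxial in the half-chair of nascent ring B, away from A(1,2) strain with the C8 methyl and from dipole alignment with the C6 carbonyl, which puts the C10 methyl on the face opposite to the C7 oxygen. The step needs exo over endo selectivity and a cycloaddition faster than a [1,5]-hydrogen shift from the inside C10 methyl, which the E geometry at C10=C1 (tether outside, no 6π-electrocyclisation possible), the twist of the tetrasubstituted C8=C9 plane out of the diene plane, high dilution and the acid scavenger are meant to secure.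

Step 15
Reactants: 24 2-[(tert-butyldimethylsilyl)oxy]-7α-[(triethylsilyl)oxy]-15-[(triisopropylsilyl)oxy]labda-1,8,13E-trien-6-one
Product: 25 2-[(tert-butyldimethylsilyl)oxy]-7α-[(triethylsilyl)oxy]-15-[(triisopropylsilyl)oxy]labda-1,8,13E-trien-6β-ol
Conditions: LiAlH4, Et2O, −78 to −20 °C; aq. potassium sodium tartrate
Reagents that add atoms: none
Why: Hydride reduction of a hindered cyclohexanone whose β face is shielded by the two syn-axial methyl groups on C4 and C10 (as in 11-oxo steroids) should proceed from the α face and give the axial 6β alcohol, the enol silyl ether and the silyl ethers being inert to LiAlH4.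

Step 16
Reactants: 25 2-[(tert-butyldimethylsilyl)oxy]-7α-[(triethylsilyl)oxy]-15-[(triisopropylsilyl)oxy]labda-1,8,13E-trien-6β-ol
Product: 26 6β,7α-dihydroxy-15-[(triisopropylsilyl)oxy]labda-8,13E-dien-2-one
Conditions: HF·pyridine, pyridine, THF, 0 °C
Reagents that add atoms: none
Why: Fluoride-mediated desilylation under pyridine-buffered HF should cleave the enol silyl ether (to the C2 ketone) and the secondary triethylsilyl ether much faster than the primary triisopropylsilyl ether, and the buffer avoids ionising the allylic C7 alcohol.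

Step 17
Reactants: 26 6β,7α-dihydroxy-15-[(triisopropylsilyl)oxy]labda-8,13E-dien-2-one
Product: 27 15-[(triisopropylsilyl)oxy]labda-8,13E-diene-2α,6β,7α-triol
Conditions: Li, NH3(l)/THF, t-BuOH (2 equiv), −78 °C until the blue colour persists; then solid NH4Cl
Reagents that add atoms: none
Why: Dissolving-metal reduction of a ketone gives the thermodynamically preferred equatorial alcohol (2α, S), whereas a hydride reagent would be steered to the axial 2β alcohol by the same two axial methyl groups, and isolated alkenes and lithium alkoxides should not be reduced under these brief conditions.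

Step 18
Reactants: 27 15-[(triisopropylsilyl)oxy]labda-8,13E-diene-2α,6β,7α-triol
Product: 28 15-[(triisopropylsilyl)oxy]labda-8,13E-diene-2α,6β,7α-triyl triacetate
Conditions: Ac2O, DMAP, pyridine, rt to 50 °C
Reagents that add atoms: acetic anhydride, CC(=O)OC(C)=O
Why: DMAP-catalysed acetylation should esterify all three secondary alcohols, with warming for the hindered axial 6β hydroxyl.

Step 19
Reactants: 28 15-[(triisopropylsilyl)oxy]labda-8,13E-diene-2α,6β,7α-triyl triacetate
Product: 29 15-hydroxylabda-8,13E-diene-2α,6β,7α-triyl triacetate (2S,5S,6S,7S,10S), the target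
Conditions: HF·pyridine, pyridine, THF, rt
Reagents that add atoms: none
Why: Fluoride cleavage of the primary silyl ether under buffered HF should leave the three acetates and both alkenes untouched.

**Compound list**
1 | hex-5-yn-2-one | CC(=O)CCC#C | starting material
2 | triethyl phosphonoacetate | CCOC(=O)CP(=O)(OCC)OCC | starting material
3 | ethyl (2E)-3-methylhept-2-en-6-ynoate | CCOC(=O)/C=C(\C)CCC#C | intermediate
4 | (2E)-3-methylhept-2-en-6-yn-1-ol | OC/C=C(\C)CCC#C | intermediate
5 | triisopropyl{[(2E)-3-methylhept-2-en-6-yn-1-yl]oxy}silane | C#CCC/C(C)=C/CO[Si](C(C)C)(C(C)C)C(C)C | intermediate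
6 | acetoxyacetyl chloride | CC(=O)OCC(Cl)=O | starting material
7 | alkynyllithium of 5 | [Li]C#CCC/C(C)=C/CO[Si](C(C)C)(C(C)C)C(C)C | intermediate
8 | alkynylzinc chloride of 5 | Cl[Zn]C#CCC/C(C)=C/CO[Si](C(C)C)(C(C)C)C(C)C | intermediate
9 | (7E)-7-methyl-2-oxo-9-[(triisopropylsilyl)oxy]non-7-en-3-yn-1-yl acetate | CC(=O)OCC(=O)C#CCC/C(C)=C/CO[Si](C(C)C)(C(C)C)C(C)C | intermediate
10 | (2S,7E)-2-hydroxy-7-methyl-9-[(triisopropylsilyl)oxy]non-7-en-3-yn-1-yl acetate | CC(=O)OC[C@@H](O)C#CCC/C(C)=C/CO[Si](C(C)C)(C(C)C)C(C)C | intermediate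
11 | bis(bromomagnesium) alkoxide of the (2S)-non-7-en-3-yne-1,2-diol | Br[Mg]OC[C@@H](O[Mg]Br)C#CCC/C(C)=C/CO[Si](C(C)C)(C(C)C)C(C)C | intermediate
12 | cyclic alkenylmagnesium chelate (magnesium bridging the C7 oxygen and C9) | Br[Mg]OC[C@@H](O[Mg]1)C(C)=C1CC/C(C)=C/CO[Si](C(C)C)(C(C)C)C(C)C | intermediate
13 | (2S,3Z,7E)-4-iodo-3,7-dimethyl-9-[(triisopropylsilyl)oxy]nona-3,7-diene-1,2-diol | OC[C@@H](O)/C(C)=C(\I)CC/C(C)=C/CO[Si](C(C)C)(C(C)C)C(C)C | intermediate
14 | (2S,3Z,7E)-4-iodo-3,7-dimethyl-1,2-bis[(triethylsilyl)oxy]-9-[(triisopropylsilyl)oxy]nona-3,7-diene | CC[Si](CC)(CC)OC[C@@H](O[Si](CC)(CC)CC)/C(C)=C(\I)CC/C(C)=C/CO[Si](C(C)C)(C(C)C)C(C)C | intermediate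
15 | (2S,3Z,7E)-4-iodo-3,7-dimethyl-2-[(triethylsilyl)oxy]-9-[(triisopropylsilyl)oxy]nona-3,7-dienal | O=C[C@@H](O[Si](CC)(CC)CC)/C(C)=C(\I)CC/C(C)=C/CO[Si](C(C)C)(C(C)C)C(C)C | intermediate
16 | (2-methylprop-1-en-1-yl)magnesium bromide | CC(C)=C[Mg]Br | starting material
17 | (5S,6Z,10E)-7-iodo-2,6,10-trimethyl-5-[(triethylsilyl)oxy]-12-[(triisopropylsilyl)oxy]dodeca-2,6,10-trien-4-ol (both C4 epimers) | CC(C)=CC(O)[C@@H](O[Si](CC)(CC)CC)/C(C)=C(\I)CC/C(C)=C/CO[Si](C(C)C)(C(C)C)C(C)C | intermediate
18 | (5S,6Z,10E)-7-iodo-2,6,10-trimethyl-5-[(triethylsilyl)oxy]-12-[(triisopropylsilyl)oxy]dodeca-2,6,10-trien-4-one | CC(C)=CC(=O)[C@@H](O[Si](CC)(CC)CC)/C(C)=C(\I)CC/C(C)=C/CO[Si](C(C)C)(C(C)C)C(C)C | intermediate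
19 | pent-3-yn-2-one | CC#CC(C)=O | starting material
20 | (3Z)-4-(4,4,5,5-tetramethyl-1,3,2-dioxaborolan-2-yl)pent-3-en-2-one | CC(=O)/C=C(\C)B1OC(C)(C)C(C)(C)O1 | intermediate
21 | (3E,5Z,7S)-4,6,10-trimethyl-5-{(3E)-3-methyl-5-[(triisopropylsilyl)oxy]pent-3-en-1-yl}-7-[(triethylsilyl)oxy]undeca-3,5,9-triene-2,8-dione | CC(C)=CC(=O)[C@@H](O[Si](CC)(CC)CC)/C(C)=C(CC/C(C)=C/CO[Si](C(C)C)(C(C)C)C(C)C)\C(C)=C\C(C)=O | intermediate
22 | lithium cross-conjugated dienolate of 21 (O-lithiated at the acetyl carbon, labdane C2) | CC(C)=CC(=O)[C@@H](O[Si](CC)(CC)CC)/C(C)=C(CC/C(C)=C/CO[Si](C(C)C)(C(C)C)C(C)C)\C(C)=C\C(=C)O[Li] | intermediate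
23 | (5S,6Z,8E)-10-[(tert-butyldimethylsilyl)oxy]-2,6,8-trimethyl-7-{(3E)-3-methyl-5-[(triisopropylsilyl)oxy]pent-3-en-1-yl}-5-[(triethylsilyl)oxy]undeca-2,6,8,10-tetraen-4-one | CC(C)=CC(=O)[C@@H](O[Si](CC)(CC)CC)/C(C)=C(CC/C(C)=C/CO[Si](C(C)C)(C(C)C)C(C)C)\C(C)=C\C(=C)O[Si](C)(C)C(C)(C)C | intermediate
24 | 2-[(tert-butyldimethylsilyl)oxy]-7α-[(triethylsilyl)oxy]-15-[(triisopropylsilyl)oxy]labda-1,8,13E-trien-6-one (5S,7S,10S) | CC(C)(C)[Si](C)(C)OC1CC(C)(C)[C@@H]2C(=O)[C@@H](O[Si](CC)(CC)CC)C(C)=C(CC/C(C)=C/CO[Si](C(C)C)(C(C)C)C(C)C)[C@@]2(C)C=1 | intermediate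
25 | 2-[(tert-butyldimethylsilyl)oxy]-7α-[(triethylsilyl)oxy]-15-[(triisopropylsilyl)oxy]labda-1,8,13E-trien-6β-ol | CC(C)(C)[Si](C)(C)OC1CC(C)(C)[C@@H]2[C@H](O)[C@@H](O[Si](CC)(CC)CC)C(C)=C(CC/C(C)=C/CO[Si](C(C)C)(C(C)C)C(C)C)[C@@]2(C)C=1 | intermediate
26 | 6β,7α-dihydroxy-15-[(triisopropylsilyl)oxy]labda-8,13E-dien-2-one | O=C1CC(C)(C)[C@@H]2[C@H](O)[C@@H](O)C(C)=C(CC/C(C)=C/CO[Si](C(C)C)(C(C)C)C(C)C)[C@@]2(C)C1 | intermediate
27 | 15-[(triisopropylsilyl)oxy]labda-8,13E-diene-2α,6β,7α-triol | O[C@H]1CC(C)(C)[C@@H]2[C@H](O)[C@@H](O)C(C)=C(CC/C(C)=C/CO[Si](C(C)C)(C(C)C)C(C)C)[C@@]2(C)C1 | intermediate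
28 | 15-[(triisopropylsilyl)oxy]labda-8,13E-diene-2α,6β,7α-triyl triacetate | CC(=O)O[C@H]1CC(C)(C)[C@@H]2[C@H](OC(C)=O)[C@@H](OC(C)=O)C(C)=C(CC/C(C)=C/CO[Si](C(C)C)(C(C)C)C(C)C)[C@@]2(C)C1 | intermediate
29 | 15-hydroxylabda-8,13E-diene-2α,6β,7α-triyl triacetate (2S,5S,6S,7S,10S), CNP0305346.2 | CC(=O)O[C@H]1CC(C)(C)[C@@H]2[C@H](OC(C)=O)[C@@H](OC(C)=O)C(C)=C(CC/C(C)=C/CO)[C@@]2(C)C1 | target

**Step count**
Total: 19 steps. Longest linear sequence: 18 steps (steps 1–10 and 12–19); step 11 is a one-step side branch.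

**Steps most likely to fail**

1. Step 14. The cycloaddition joins two fully substituted termini (the gem-dimethyl dienophile carbon and the methyl-bearing diene terminus). It may be slow enough that a [1,5]-hydrogen shift from the inside C10 methyl or loss of the enol silyl group overtakes it, or the exo/endo (trans/cis ring fusion) selectivity may be poor. Fallback, an anionic intramolecular double Michael reaction: the route is left at bis-enone 21, which with LiN(SiMe3)2 in THF at −78 to 0 °C should give dienolate 22. This should add through C3 to C4 of the enone, and the resulting enolate carbon C5 should then add to C10, giving lithium 6-oxo-7α-[(triethylsilyl)oxy]-15-[(triisopropylsilyl)oxy]labda-1,8,13E-trien-2-olate F1. Silylation in the same flask with t-BuMe2SiCl/DMPU returns to the route at 24.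

2. Step 13. Enolisation may be unselective: removal of the C7 hydrogen (epimerisation), removal of a γ-methyl hydrogen of the C6 enone, or silylation at both ketones. Fallback, making the silyloxydiene before the second enone is present: the route is left at boronate 20, which with t-BuMe2SiOTf/Et3N in CH2Cl2 at −78 to 0 °C should give tert-butyldimethyl{[(3Z)-4-(4,4,5,5-tetramethyl-1,3,2-dioxaborolan-2-yl)penta-1,3-dien-2-yl]oxy}silane F2. Suzuki–Miyaura coupling of this boronate with iodo enone 18 (Pd(dppf)Cl2, K3PO4, THF with a little water, rt) returns to the route at 23.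

3. Step 6. Carbometalation of the hindered internal alkyne as a bis-alkoxide may be sluggish, may add with the wrong regiochemistry or incomplete anti selectivity, or the alkenylmagnesium species may be protonated before iodination. Fallback, carbometalation on an unhindered primary propargylic alcohol with C7 set afterwards and the enone unveiled by rearrangement: the route is left at alkyne 5.
   - n-BuLi then (CH2O)n should give (6E)-6-methyl-8-[(triisopropylsilyl)oxy]oct-6-en-2-yn-1-ol F3.
   - MeMgBr/CuI then I2 should give (2Z,6E)-3-iodo-2,6-dimethyl-8-[(triisopropylsilyl)oxy]octa-2,6-dien-1-ol F4.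
   - MnO2 in CH2Cl2 should give (2Z,6E)-3-iodo-2,6-dimethyl-8-[(triisopropylsilyl)oxy]octa-2,6-dienal F5.
   - Me2Zn/ProPhenol-catalysed addition of 2-methylbut-3-yn-2-ol (ligand enantiomer chosen for the 5R carbinol) should give (5R,6Z,10E)-7-iodo-2,6,10-trimethyl-12-[(triisopropylsilyl)oxy]dodeca-6,10-dien-3-yne-2,5-diol F6.
   - Et3SiCl/imidazole at the secondary hydroxyl only should give (5R,6Z,10E)-7-iodo-2,6,10-trimethyl-5-[(triethylsilyl)oxy]-12-[(triisopropylsilyl)oxy]dodeca-6,10-dien-3-yn-2-ol F7.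
   - Ph3PAuNTf2-catalysed Meyer–Schuster rearrangement of the tertiary propargylic alcohol returns to the route at 18.

**Further compounds**
F1 | step 14 | lithium 6-oxo-7α-[(triethylsilyl)oxy]-15-[(triisopropylsilyl)oxy]labda-1,8,13E-trien-2-olate | [Li]OC1CC(C)(C)[C@@H]2C(=O)[C@@H](O[Si](CC)(CC)CC)C(C)=C(CC/C(C)=C/CO[Si](C(C)C)(C(C)C)C(C)C)[C@@]2(C)C=1
F2 | step 13 | tert-butyldimethyl{[(3Z)-4-(4,4,5,5-tetramethyl-1,3,2-dioxaborolan-2-yl)penta-1,3-dien-2-yl]oxy}silane | C=C(O[Si](C)(C)C(C)(C)C)/C=C(\C)B1OC(C)(C)C(C)(C)O1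
F3 | step 6 | (6E)-6-methyl-8-[(triisopropylsilyl)oxy]oct-6-en-2-yn-1-ol | OCC#CCC/C(C)=C/CO[Si](C(C)C)(C(C)C)C(C)C
F4 | step 6 | (2Z,6E)-3-iodo-2,6-dimethyl-8-[(triisopropylsilyl)oxy]octa-2,6-dien-1-ol | OC/C(C)=C(\I)CC/C(C)=C/CO[Si](C(C)C)(C(C)C)C(C)C
F5 | step 6 | (2Z,6E)-3-iodo-2,6-dimethyl-8-[(triisopropylsilyl)oxy]octa-2,6-dienal | O=C/C(C)=C(\I)CC/C(C)=C/CO[Si](C(C)C)(C(C)C)C(C)C
F6 | step 6 | (5R,6Z,10E)-7-iodo-2,6,10-trimethyl-12-[(triisopropylsilyl)oxy]dodeca-6,10-dien-3-yne-2,5-diol | CC(C)(O)C#C[C@@H](O)/C(C)=C(\I)CC/C(C)=C/CO[Si](C(C)C)(C(C)C)C(C)C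
F7 | step 6 | (5R,6Z,10E)-7-iodo-2,6,10-trimethyl-5-[(triethylsilyl)oxy]-12-[(triisopropylsilyl)oxy]dodeca-6,10-dien-3-yn-2-ol | CC(C)(O)C#C[C@@H](O[Si](CC)(CC)CC)/C(C)=C(\I)CC/C(C)=C/CO[Si](C(C)C)(C(C)C)C(C)C
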